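- Over the 20 h allowed I had to place the peak of target in a flask whose own west run stopped at 10.0 h.

- west: starting material 12 mM; coupling partner 0.90 equiv; second substrate 0.20 equiv; third substrate 1 equiv; the very flask that is asked about, followed so far
- flask: starting material 12 mM; coupling partner 0.900 equiv; second substrate 0.200 equiv; third substrate 1.00 equiv; time 20 h

west run (percent of the starting material charged)

| time / h | target / % | starting material / % |
|---|---|---|
| 0.250 | 12.4 | 88.0 |
| 0.667 | 17.7 | 82.5 |
| 1.50 | 17.2 | 82.9 |
| 4.00 | 9.2 | 91.5 |
| 10.0 | 2.6 | 97.0 |

(readings scatter by 0.3 percentage points)

- target is meant together with its idle adduct
- the earlier runs were read with a standard deviation of 0.3 percentage points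
- steps thought possible: starting material + coupling partner <-> target; second substrate + coupling partner -> second product; third substrate + coupling partner -> third product; target -> over-reaction product; second substrate + target <-> idle adduct

1. time, not beyond 20 h, at which the flask holds most target
2. the amount of target, in percent of the starting material charged, at that time
3. the first time at which target reaches 13%, in the same percent

- In the west run, target read 17.7% at 0.667 h and 17.2% at 1.50 h, so I placed the peak near those readings; by 10.0 h target had fallen to 2.6%, while starting material had returned to 97.0%.
- A rate constant says how fast a step runs, but I reckoned what the flask could end with from what was left of each charge. Coupling partner goes to second and third substrate one for one and without return, whereas target can give it back.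
- Charged coupling partner minus both charged substrates came to −0.300 equiv; I called this the partner reserve.
- The reserve was negative, with less coupling partner than the two substrates could take, which made coupling partner the limiting reagent of this flask. I therefore expected target to be a passing stage, and the two substrates to stand at 0.300 equiv between them once target had given its coupling partner back.
- The forecast gave 18.3% at 1 h and 13% first at 0.28 h, on this ground: “The flask has the same charge as the west run, so I read the curve directly”.
- The flask gave 18.5% at 0.914 h and reached 13% first at 0.280 h; at 20.0 h it held 0.437% target, so its target has to be taken early.

    starting material + coupling partner ⇌ target (K = 97.0 M⁻¹, k = 0.0210 M⁻¹ s⁻¹)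
    second substrate + coupling partner → second product (k = 0.290 M⁻¹ s⁻¹)
    third substrate + coupling partner → third product (k = 0.0310 M⁻¹ s⁻¹)
    target → over-reaction product (k = 2.30 × 10⁻⁷ s⁻¹)
    second substrate + target ⇌ idle adduct, settled at all times (K = 1200 M⁻¹)

- At 200 h this flask held 0.301 equiv of the two substrates and 0% of its coupling partner. The neighbour flask with 3.60 equiv of coupling partner has a reserve of 2.40 equiv, and it reached 66.8% target at best. At 20.0 h its substrates stood at 0% and 0%, its target at 66.1% and its over-reaction product at 1.09%. Subtracting those two products from the reserve leaves 48.0% of its coupling partner, and that neighbour flask held 48.0%.

All runs were generated by integration for an exercise, and the scatter is random.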